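At late times, at 80 min, I have no reading, so I begin where the earlier runs end, at 10 min, and carry the order forward from there.

| flask | starting material | reagent | remark | time |
|---|---|---|---|---|
| Saturday's | 6.9 mM | 100 mM | run made earlier |  |
| Friday's | 71 mM | 100 mM | run made earlier |  |
| Thursday's | 20 mM | 160 mM | run made earlier |  |
| winter | 5.0 mM | 300 mM |  | 10 min |
| dusk | 20 mM | 100 mM |  | 10 min |
| spring | 6.0 mM | 60.0 mM |  | 10 min |
| midnight | 60 mM | 100 mM |  | 10 min |

| run | time / min | target / % | over-reaction product / % | side product / % |
|---|---|---|---|---|
| Saturday's | 1.33 | 0 | 3 | 4 |
| Saturday's | 4.00 | 5 | 2 | 4 |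
| Saturday's | 6.00 | 8 | 3 | 0 |
| Saturday's | 10.0 | 12 | 6 | 3 |
| Friday's | 2.50 | 0 | 0 | 1 |
| Friday's | 5.00 | 4 | 1 | 7 |
| Friday's | 8.00 | 4 | 0 | 14 |
| Friday's | 10.0 | 6 | 0 | 20 |
| Thursday's | 0.833 | 3 | 0 | 3 |
| Thursday's | 2.00 | 0 | 2 | 0 |
| Thursday's | 4.00 | 4 | 0 | 4 |
| Thursday's | 10.0 | 11 | 4 | 9 |

(scatter of a reading: 2 percentage points)

- percentages count the starting material that a species holds: one side product counts as two

- the flasks by share of target in all that became target or over-reaction product or side product, highest first, at 10 min (winter / dusk / spring / midnight)
- the same order at 80 min (winter / dusk / spring / midnight)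
- the share of target in all that became target or over-reaction product or side product of the flask you put first, at 10 min
- the share of target in all that became target or over-reaction product or side product of the flask you put last, at 10 min

I work with the fraction left. For each unit of target standing at 10 min, I count what has gone to side product and what has gone to over-reaction product. The share of target, its selectivity, is then one over one plus those two loads. I assume each load grows with one charge. Side product per target per mM of starting material charged reads 0.0362 mM⁻¹, 0.0469 mM⁻¹ and 0.0409 mM⁻¹ in Saturday's, Friday's and Thursday's runs, though the charge spans ten times. Pooled, this gives the side load 0.0439 mM⁻¹. Pooled the same way per mM of reagent, the over-reaction load is 0.00281 mM⁻¹.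

These give spring 69.8%, winter 48.5%, dusk 46.3% and midnight 25.5%.

The weak link is the over-reaction load, which rests on few percentage points, so its scatter is 34.6% of its value. Reforged with that spread, winter runs from 42.5% to 56.5% and dusk from 44.3% to 48.5%. I keep winter above dusk, but as a close call.

By 80 min I expect the over-reaction load to go on growing with the reagent charge, and winter's reagent charge is larger than any other. So I put winter last, behind spring, dusk and midnight, which keep their order from 10 min.

The forecast reads spring > dusk > winter > midnight at 10 min and spring > dusk > midnight > winter at 80 min, with 68% first and 23% last, “the last being side-product dominated”, and its order at 10 min differs from mine in putting dusk above winter.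

The flasks give spring > winter > dusk > midnight, with spring 75.8%, winter 52.1%, dusk 49.5% and midnight 25.4%, and at 80 min spring > dusk > midnight > winter.

    starting material → intermediate (k = 0.0570 min⁻¹)
    reagent + intermediate → target (k = 1.60 L mol⁻¹ min⁻¹)
    reagent + target → over-reaction product (k = 0.370 L mol⁻¹ min⁻¹)
    starting material ⇌ dormant form (K = 0.830, k = 0.270 min⁻¹)
    starting material + target → side product (k = 11.0 L mol⁻¹ min⁻¹)

Midnight's own side product per target per mM comes to 0.0460 mM⁻¹, beside my side load of 0.0439 mM⁻¹. I take the same reckoning to a flask like midnight but charged with 240 mM of starting material. Its side load term is 10.5 and its over-reaction term 0.281, so I reckon a share of 8.46%. At 10.0 min that flask holds 23.0% as side product against 1.72% as target, and its share is 6.85%.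

The runs were computed on assumed constants, noise included.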